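Chain numbering runs from C1 (lactone C=O) to C12 (methyl). The plan rests on the cis-2,5-disubstituted oxolane ring (C7, C8, C9, C10 and the ring O). Its side-chain carbons C6 and C11 lie on one face, so an added C5–C11 bond turns the core into an 8-oxabicyclo[3.2.1]octan-3-one (C5 = ketone), the (4+3) adduct of furan and a 1-alkoxy-oxyallyl cation.
Late disconnections: the C11–O ester bond (Z-4-methoxycinnamic acid), C2=C3 (ring-closing metathesis of the C5 acrylate), C4–C5 (allylboration of the C5 aldehyde) and C11–C12 (chelate-controlled methyl addition to the C11 aldehyde).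
Unzipping: C5–C11 is cut by ozonolysis of the kinetic C5=C11 enol silane. C6–C7 and C10–C11 come from the cycloaddition, which also fixes C6, C7 and C10 under a removable (S)-1-phenylethyl ether.
Ring order: the oxygen-bridged seven-membered carbocycle (holding the future oxolane) forms in step 3, the carbocycle is opened in step 7, and the dihydropyranone closes in step 14.

Key step: step 3

Assumption: the (S)-1-phenylethyl group is taken to leave open the face of cation 6 that leads to (1R,2S,5R)-7. If the sense proves opposite, (R)-1-phenylethanol is used in step 1 and nothing else changes.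

Step 1
Reactants: 1 1,1-dimethoxypropan-2-one; 2 (S)-1-phenylethanol
Product: 3 1-methoxy-1-[(S)-1-phenylethoxy]propan-2-one (acetal carbon as epimer mixture)
Conditions: 1 (excess), PPTS (cat.), cyclohexane, reflux, MeOH removed over 4 Å MS
Reagents that add atoms: none
Why: Acid-catalysed transacetalisation via the oxocarbenium ion is driven by methanol removal and held at single exchange by the excess of 1, the carbinol C–O bond of 2 is never broken so its configuration is kept, and the new acetal centre is erased in step 3.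

Step 2
Reactants: 3 1-methoxy-1-[(S)-1-phenylethoxy]propan-2-one
Product: 4 triethyl({3-methoxy-3-[(S)-1-phenylethoxy]prop-1-en-2-yl}oxy)silane
Conditions: LDA, THF, −78 °C; TESCl, −78 °C to rt
Reagents that add atoms: chlorotriethylsilane, CC[Si](Cl)(CC)CC
Why: Kinetic enolisation of the methyl ketone at CH3 (the acetal C–H is hindered and electronically disfavoured) followed by O-silylation is standard enol silane formation and touches no stereocentre.

Step 3
Reactants: 4 triethyl({3-methoxy-3-[(S)-1-phenylethoxy]prop-1-en-2-yl}oxy)silane; 5 furan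
Product: 7 (1R,2S,5R)-2-[(S)-1-phenylethoxy]-8-oxabicyclo[3.2.1]oct-6-en-3-one (alkoxy group equatorial), via silyloxyallyl cation 6 (not isolated)
Conditions: furan (excess), TMSOTf (0.1 equiv), CH2Cl2, −95 °C; aq. NaHCO3; minor diastereomer removed by chromatography
Reagents that add atoms: none
Why: The silyl triflate silylates and expels the less hindered methoxy group of 4 to give the 1-alkoxy-2-silyloxyallyl cation 6, whose two termini bond to C2 and C5 of furan (C6–C7 and C10–C11 in target numbering), in concert or by way of a furan-stabilised cation, after which loss of the triethylsilyl group to triflate frees ketone 7 and a silyl triflate that carries the chain. The closest known reaction is the intermolecular (4+3) cycloaddition of furan with heteroatom-stabilised silyloxyallyl cations made from enol silanes of α-keto acetals. The seven-membered carbocycle closes by cycloaddition of the 4π furan with the 2π allyl cation, the oxygen bridge and with it the future oxolane arriving in the same event, so no chain cyclisation is involved. C7 and C10 must be cis because both new bonds form on one face of the flat furan, C6 carries its alkoxy group equatorial because the W-shaped cation reacts through the compact transition state, and the absolute sense of all three centres follows from the cation face that the phenyl group of the auxiliary leaves open. The step needs ionisation of OMe in preference to the phenylethoxy group, which sterics and the very low temperature should secure, and it needs facial discrimination, which is backed up by the fact that the two possible adducts are separable diastereomers. An axial epimer at C6, should any form, can be equilibrated with mild base to the more stable equatorial one.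

Step 4
Reactants: 7 (1R,2S,5R)-2-[(S)-1-phenylethoxy]-8-oxabicyclo[3.2.1]oct-6-en-3-one
Product: 8 (1R,2S,5S)-2-hydroxy-8-oxabicyclo[3.2.1]octan-3-one
Conditions: H2 (1 atm), 10% Pd/C, EtOH, rt
Reagents that add atoms: none
Why: Heterogeneous hydrogenation saturates the strained C8=C9 alkene and the same catalyst hydrogenolyses the secondary benzylic C–O bond, which frees C6–OH without touching C6, C7 or C10.

Step 5
Reactants: 8 (1R,2S,5S)-2-hydroxy-8-oxabicyclo[3.2.1]octan-3-one
Product: 9 (1R,2S,5S)-2-(tert-butyldimethylsilyloxy)-8-oxabicyclo[3.2.1]octan-3-one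
Conditions: TBSCl, imidazole, DMF, rt
Reagents that add atoms: tert-butylchlorodimethylsilane, CC(C)(C)[Si](C)(C)Cl
Why: Silylation of an equatorial secondary alcohol under weakly basic conditions should not isomerise the ketol and installs the group that masks C6–OH until the last step.

Step 6
Reactants: 9 (1R,2S,5S)-2-(tert-butyldimethylsilyloxy)-8-oxabicyclo[3.2.1]octan-3-one
Product: 10 (1R,2S,5S)-2-(tert-butyldimethylsilyloxy)-3-(trimethylsilyloxy)-8-oxabicyclo[3.2.1]oct-3-ene
Conditions: TMSCl, LDA (in situ quench), THF, −78 °C; pentane, cold aq. NaHCO3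
Reagents that add atoms: chlorotrimethylsilane, C[Si](C)(C)Cl
Why: Kinetic enolisation with in situ silyl trapping removes the axial proton of the free α′-methylene (C11) in preference to the hindered oxygen-bearing C6–H, and at −78 °C the bridged enolate should not expel the ring oxygen because the C10–O bond lies nearly orthogonal to the enolate π system.

Step 7
Reactants: 10 (1R,2S,5S)-2-(tert-butyldimethylsilyloxy)-3-(trimethylsilyloxy)-8-oxabicyclo[3.2.1]oct-3-ene
Product: 12 (2S)-2-(tert-butyldimethylsilyloxy)-2-[(2R,5S)-5-formyloxolan-2-yl]acetic acid, via trimethylsilyl ester 11 (not isolated)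
Conditions: O3, CH2Cl2, −78 °C; Me2S, −78 °C to rt; pH 4 aqueous work-up, used crude
Reagents that add atoms: ozone, [O-][O+]=O
Why: Ozonolysis of a silyl enol ether cleaves the only C=C bond (C5=C11), reduction of the peroxidic intermediate gives the C11 aldehyde, the C5 silyl ester hydrolyses on work-up, and the cis placement of C6 and C11 on the oxolane is inherited from the bicycle.

Step 8
Reactants: 12 (2S)-2-(tert-butyldimethylsilyloxy)-2-[(2R,5S)-5-formyloxolan-2-yl]acetic acid
Product: 13 methyl (2S)-2-(tert-butyldimethylsilyloxy)-2-[(2R,5S)-5-formyloxolan-2-yl]acetate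
Conditions: TMSCHN2, toluene/MeOH, 0 °C
Reagents that add atoms: (trimethylsilyl)diazomethane, C[Si](C)(C)C=[N+]=[N-]
Why: Diazoalkane esterification of the acid is fast and non-basic, so the epimerisable C10 and C6 centres are left alone and the aldehyde, which reacts only slowly without a Lewis acid, survives.

Step 9
Reactants: 13 methyl (2S)-2-(tert-butyldimethylsilyloxy)-2-[(2R,5S)-5-formyloxolan-2-yl]acetate
Product: 14 methyl (2S)-2-(tert-butyldimethylsilyloxy)-2-{(2R,5S)-5-[(1S)-1-hydroxyethyl]oxolan-2-yl}acetate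
Conditions: MgBr2·OEt2, CH2Cl2, −78 °C; MeMgBr (Et2O, 1.2 equiv), −78 °C; cold aqueous quench
Reagents that add atoms: methylmagnesium bromide, C[Mg]Br
Why: In this Cram-chelate Grignard addition magnesium ties the aldehyde oxygen to the oxolane oxygen in a five-membered chelate, methyl attacks from the side of C10–H away from C9 and so sets (11S), threo to C10, while at −78 °C the aldehyde reacts far faster than the hindered α-silyloxy ester.

Step 10
Reactants: 14 methyl (2S)-2-(tert-butyldimethylsilyloxy)-2-{(2R,5S)-5-[(1S)-1-hydroxyethyl]oxolan-2-yl}acetate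
Product: 15 methyl (2S)-2-(tert-butyldimethylsilyloxy)-2-{(2R,5S)-5-[(1S)-1-(triethylsilyloxy)ethyl]oxolan-2-yl}acetate
Conditions: TESCl, imidazole, CH2Cl2, 0 °C
Reagents that add atoms: chlorotriethylsilane, CC[Si](Cl)(CC)CC
Why: Routine silylation gives C11–OH a triethylsilyl ether that survives hydride, borane and metathesis chemistry and can later be removed in the presence of the C6 TBS ether.

Step 11
Reactants: 15 methyl (2S)-2-(tert-butyldimethylsilyloxy)-2-{(2R,5S)-5-[(1S)-1-(triethylsilyloxy)ethyl]oxolan-2-yl}acetate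
Product: 16 (2S)-2-(tert-butyldimethylsilyloxy)-2-{(2R,5S)-5-[(1S)-1-(triethylsilyloxy)ethyl]oxolan-2-yl}acetaldehyde
Conditions: DIBAL-H (1.1 equiv), CH2Cl2, −78 °C; MeOH, aq. Rochelle salt; used at once
Reagents that add atoms: none
Why: Partial ester reduction with DIBAL-H stops at the aluminium hemiacetal, which the neighbouring silyloxy oxygen stabilises at −78 °C, so the C5 aldehyde appears only on work-up and C6 is not epimerised.

Step 12
Reactants: 16 (2S)-2-(tert-butyldimethylsilyloxy)-2-{(2R,5S)-5-[(1S)-1-(triethylsilyloxy)ethyl]oxolan-2-yl}acetaldehyde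
Product: 17 (1R,2R)-1-(tert-butyldimethylsilyloxy)-1-{(2R,5S)-5-[(1S)-1-(triethylsilyloxy)ethyl]oxolan-2-yl}pent-4-en-2-ol (C5 is R; C6 is unchanged in space and only its descriptor switches by CIP ranking)
Conditions: B-allyldiisopinocampheylborane of the (−)-α-pinene series, Et2O, −78 °C; NaOH, H2O2, 0 °C to rt
Reagents that add atoms: B-allyldiisopinocampheylborane of the (−)-α-pinene series, C=CCB([C@H]1C[C@H]2C[C@@H]([C@@H]1C)C2(C)C)[C@H]1C[C@H]2C[C@@H]([C@@H]1C)C2(C)C
Why: Brown allylboration through a closed chair transition state delivers allyl to the aldehyde face that gives (5R), which is also the Felkin–Anh (5,6-anti) face of the α-silyloxy aldehyde, so reagent and substrate control are matched.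

Step 13
Reactants: 17 (1R,2R)-1-(tert-butyldimethylsilyloxy)-1-{(2R,5S)-5-[(1S)-1-(triethylsilyloxy)ethyl]oxolan-2-yl}pent-4-en-2-ol
Product: 18 (1S,2R)-1-(tert-butyldimethylsilyloxy)-1-{(2R,5S)-5-[(1S)-1-(triethylsilyloxy)ethyl]oxolan-2-yl}pent-4-en-2-yl prop-2-enoate
Conditions: acryloyl chloride, Et3N, DMAP (cat.), CH2Cl2, 0 °C
Reagents that add atoms: acryloyl chloride, C=CC(=O)Cl
Why: O-acylation of the only free hydroxyl with a small reactive acid chloride brings in C1 and C2 with retention at C5.

Step 14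
Reactants: 18 (1S,2R)-1-(tert-butyldimethylsilyloxy)-1-{(2R,5S)-5-[(1S)-1-(triethylsilyloxy)ethyl]oxolan-2-yl}pent-4-en-2-yl prop-2-enoate
Product: 19 (6R)-6-[(S)-(tert-butyldimethylsilyloxy){(2R,5S)-5-[(1S)-1-(triethylsilyloxy)ethyl]oxolan-2-yl}methyl]-5,6-dihydro-2H-pyran-2-one
Conditions: Grubbs II catalyst (5 mol %), CH2Cl2 (dilute), reflux
Reagents that add atoms: none
Why: Ring-closing metathesis of an acrylate with a terminal alkene is the standard entry to 5,6-dihydropyran-2-ones, is driven by loss of ethene, and gives the cis C2=C3 bond that the six-membered ring demands.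

Step 15
Reactants: 19 (6R)-6-[(S)-(tert-butyldimethylsilyloxy){(2R,5S)-5-[(1S)-1-(triethylsilyloxy)ethyl]oxolan-2-yl}methyl]-5,6-dihydro-2H-pyran-2-one
Product: 20 (6R)-6-[(S)-(tert-butyldimethylsilyloxy){(2R,5S)-5-[(1S)-1-hydroxyethyl]oxolan-2-yl}methyl]-5,6-dihydro-2H-pyran-2-one
Conditions: AcOH/THF/H2O, rt
Reagents that add atoms: none
Why: Mild acid hydrolysis cleaves the less hindered triethylsilyl ether much faster than the flanked secondary TBS ether and leaves the unsaturated lactone intact.

Step 16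
Reactants: 21 4-methoxybenzaldehyde
Product: 22 methyl (2Z)-3-(4-methoxyphenyl)prop-2-enoate
Conditions: methyl bis(2,2,2-trifluoroethyl)phosphonoacetate, KHMDS, 18-crown-6, THF, −78 °C
Reagents that add atoms: methyl bis(2,2,2-trifluoroethyl)phosphonoacetate, COC(=O)CP(=O)(OCC(F)(F)F)OCC(F)(F)F
Why: In the Still–Gennari olefination the electron-poor phosphonate with a dissociated potassium counter-ion eliminates quickly from the kinetic syn adduct, which should give the Z-enoate from an aromatic aldehyde.

Step 17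
Reactants: 22 methyl (2Z)-3-(4-methoxyphenyl)prop-2-enoate
Product: 23 (2Z)-3-(4-methoxyphenyl)prop-2-enoic acid
Conditions: LiOH, THF/H2O, rt, dark; 1 M HCl to pH 3
Reagents that add atoms: lithium hydroxide, [Li+].[OH-]
Why: Saponification by acyl–oxygen cleavage does not involve the alkene, and exclusion of light guards the Z geometry.

Step 18
Reactants: 20 (6R)-6-[(S)-(tert-butyldimethylsilyloxy){(2R,5S)-5-[(1S)-1-hydroxyethyl]oxolan-2-yl}methyl]-5,6-dihydro-2H-pyran-2-one; 23 (2Z)-3-(4-methoxyphenyl)prop-2-enoic acid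
Product: 24 (1S)-1-[(2S,5R)-5-{(S)-(tert-butyldimethylsilyloxy)[(2R)-6-oxo-3,6-dihydro-2H-pyran-2-yl]methyl}oxolan-2-yl]ethyl (2Z)-3-(4-methoxyphenyl)prop-2-enoate
Conditions: DCC, DMAP (cat.), CH2Cl2, 0 °C to rt, dark
Reagents that add atoms: none
Why: Steglich esterification acylates the only free hydroxyl (a lightly hindered methyl carbinol) with retention at C11, and low temperature, catalytic DMAP and darkness are chosen to keep the Z alkene.

Step 19
Reactants: 24 (1S)-1-[(2S,5R)-5-{(S)-(tert-butyldimethylsilyloxy)[(2R)-6-oxo-3,6-dihydro-2H-pyran-2-yl]methyl}oxolan-2-yl]ethyl (2Z)-3-(4-methoxyphenyl)prop-2-enoate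
Product: 25 (1S)-1-[(2S,5R)-5-{(S)-hydroxy[(2R)-6-oxo-3,6-dihydro-2H-pyran-2-yl]methyl}oxolan-2-yl]ethyl (2Z)-3-(4-methoxyphenyl)prop-2-enoate (CNP0080290.1)
Conditions: HF·pyridine, THF, 0 °C to rt (plastic vessel)
Reagents that add atoms: none
Why: Fluoride desilylation in an acidic medium frees C6–OH without forming an alkoxide, which avoids oxa-Michael addition of C6–O to C3, acyl migration and Z to E drift.

Compound list
1 | 1,1-dimethoxypropan-2-one | CC(=O)C(OC)OC | starting material
2 | (S)-1-phenylethanol | C[C@H](O)c1ccccc1 | starting material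
3 | 1-methoxy-1-[(S)-1-phenylethoxy]propan-2-one (acetal epimers) | CC(=O)C(OC)O[C@@H](C)c1ccccc1 | intermediate
4 | triethyl({3-methoxy-3-[(S)-1-phenylethoxy]prop-1-en-2-yl}oxy)silane (acetal epimers) | C=C(O[Si](CC)(CC)CC)C(OC)O[C@@H](C)c1ccccc1 | intermediate
5 | furan | c1ccoc1 | starting material
6 | 1-[(S)-1-phenylethoxy]-2-(triethylsilyloxy)allyl cation (not isolated) | C=C(O[Si](CC)(CC)CC)C=[O+][C@@H](C)c1ccccc1 | intermediate
7 | (1R,2S,5R)-2-[(S)-1-phenylethoxy]-8-oxabicyclo[3.2.1]oct-6-en-3-one | C1[C@@H]2C=C[C@H]([C@H](O[C@@H](C)c3ccccc3)C1=O)O2 | intermediate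
8 | (1R,2S,5S)-2-hydroxy-8-oxabicyclo[3.2.1]octan-3-one | C1[C@@H]2CC[C@H]([C@H](O)C1=O)O2 | intermediate
9 | (1R,2S,5S)-2-(tert-butyldimethylsilyloxy)-8-oxabicyclo[3.2.1]octan-3-one | C1[C@@H]2CC[C@H]([C@H](O[Si](C)(C)C(C)(C)C)C1=O)O2 | intermediate
10 | (1R,2S,5S)-2-(tert-butyldimethylsilyloxy)-3-(trimethylsilyloxy)-8-oxabicyclo[3.2.1]oct-3-ene | C1=C(O[Si](C)(C)C)[C@@H](O[Si](C)(C)C(C)(C)C)[C@H]2CC[C@@H]1O2 | intermediate
11 | trimethylsilyl (2S)-2-(tert-butyldimethylsilyloxy)-2-[(2R,5S)-5-formyloxolan-2-yl]acetate (not isolated) | O=C[C@@H]1CC[C@H]([C@H](O[Si](C)(C)C(C)(C)C)C(=O)O[Si](C)(C)C)O1 | intermediate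
12 | (2S)-2-(tert-butyldimethylsilyloxy)-2-[(2R,5S)-5-formyloxolan-2-yl]acetic acid | O=C[C@@H]1CC[C@H]([C@H](O[Si](C)(C)C(C)(C)C)C(=O)O)O1 | intermediate
13 | methyl (2S)-2-(tert-butyldimethylsilyloxy)-2-[(2R,5S)-5-formyloxolan-2-yl]acetate | O=C[C@@H]1CC[C@H]([C@H](O[Si](C)(C)C(C)(C)C)C(=O)OC)O1 | intermediate
14 | methyl (2S)-2-(tert-butyldimethylsilyloxy)-2-{(2R,5S)-5-[(1S)-1-hydroxyethyl]oxolan-2-yl}acetate | C[C@H](O)[C@@H]1CC[C@H]([C@H](O[Si](C)(C)C(C)(C)C)C(=O)OC)O1 | intermediate
15 | methyl (2S)-2-(tert-butyldimethylsilyloxy)-2-{(2R,5S)-5-[(1S)-1-(triethylsilyloxy)ethyl]oxolan-2-yl}acetate | C[C@H](O[Si](CC)(CC)CC)[C@@H]1CC[C@H]([C@H](O[Si](C)(C)C(C)(C)C)C(=O)OC)O1 | intermediate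
16 | (2S)-2-(tert-butyldimethylsilyloxy)-2-{(2R,5S)-5-[(1S)-1-(triethylsilyloxy)ethyl]oxolan-2-yl}acetaldehyde | C[C@H](O[Si](CC)(CC)CC)[C@@H]1CC[C@H]([C@H](O[Si](C)(C)C(C)(C)C)C=O)O1 | intermediate
17 | (1R,2R)-1-(tert-butyldimethylsilyloxy)-1-{(2R,5S)-5-[(1S)-1-(triethylsilyloxy)ethyl]oxolan-2-yl}pent-4-en-2-ol | C[C@H](O[Si](CC)(CC)CC)[C@@H]1CC[C@H]([C@H](O[Si](C)(C)C(C)(C)C)[C@H](O)CC=C)O1 | intermediate
18 | (1S,2R)-1-(tert-butyldimethylsilyloxy)-1-{(2R,5S)-5-[(1S)-1-(triethylsilyloxy)ethyl]oxolan-2-yl}pent-4-en-2-yl prop-2-enoate | C[C@H](O[Si](CC)(CC)CC)[C@@H]1CC[C@H]([C@H](O[Si](C)(C)C(C)(C)C)[C@H](OC(=O)C=C)CC=C)O1 | intermediate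
19 | (6R)-6-[(S)-(tert-butyldimethylsilyloxy){(2R,5S)-5-[(1S)-1-(triethylsilyloxy)ethyl]oxolan-2-yl}methyl]-5,6-dihydro-2H-pyran-2-one | C[C@H](O[Si](CC)(CC)CC)[C@@H]1CC[C@H]([C@H](O[Si](C)(C)C(C)(C)C)[C@H]2CC=CC(=O)O2)O1 | intermediate
20 | (6R)-6-[(S)-(tert-butyldimethylsilyloxy){(2R,5S)-5-[(1S)-1-hydroxyethyl]oxolan-2-yl}methyl]-5,6-dihydro-2H-pyran-2-one | C[C@H](O)[C@@H]1CC[C@H]([C@H](O[Si](C)(C)C(C)(C)C)[C@H]2CC=CC(=O)O2)O1 | intermediate
21 | 4-methoxybenzaldehyde | COc1ccc(C=O)cc1 | starting material
22 | methyl (2Z)-3-(4-methoxyphenyl)prop-2-enoate | COC(=O)/C=C\c1ccc(OC)cc1 | intermediate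
23 | (2Z)-3-(4-methoxyphenyl)prop-2-enoic acid | OC(=O)/C=C\c1ccc(OC)cc1 | intermediate
24 | C6-O-TBS ether of the target | COc1ccc(/C=C\C(=O)O[C@@H](C)[C@@H]2CC[C@H]([C@H](O[Si](C)(C)C(C)(C)C)[C@H]3CC=CC(=O)O3)O2)cc1 | intermediate
25 | CNP0080290.1, (5R,6S,7R,10S,11S) in chain numbering | COc1ccc(/C=C\C(=O)O[C@@H](C)[C@@H]2CC[C@H]([C@H](O)[C@H]3CC=CC(=O)O3)O2)cc1 | target

Total step count: 19. Longest linear sequence: 17 steps (steps 1 to 15, 18 and 19, from 1,1-dimethoxypropan-2-one). Steps 16 and 17 form the side branch.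

Steps most likely to fail

1. Step 3.
- What may go wrong: the auxiliary may discriminate the two cation faces too weakly. The phenylethoxy group may ionise in competition with methoxy. Furan may be alkylated without ring closure.
- Fallback (sets out from 5, returns at 9): absolute control is moved from an auxiliary to a chiral base.
- Furan 5 undergoes the parent (4+3) cycloaddition with the oxyallyl species from 1,1,3,3-tetrabromoacetone (Zn, B(OEt)3, THF) to give 2,4-dibromo-8-oxabicyclo[3.2.1]oct-6-en-3-one F1.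
- Zn–Cu couple in NH4Cl/MeOH reduces this to meso-8-oxabicyclo[3.2.1]oct-6-en-3-one F2, and hydrogenation (H2, Pd/C) gives meso-8-oxabicyclo[3.2.1]octan-3-one F3.
- Enantiotopic deprotonation follows, with a homochiral lithium bis(1-phenylethyl)amide (LiCl, TMSCl in situ, THF, −100 °C). The antipode is chosen that removes the axial proton at the future C6. This gives (1R,5S)-3-(trimethylsilyloxy)-8-oxabicyclo[3.2.1]oct-2-ene F4.
- Rubottom oxidation (mCPBA, NaHCO3, then dilute acid) should deliver oxygen from the exo face to give the axial ketol (1R,2R,5S)-2-hydroxy-8-oxabicyclo[3.2.1]octan-3-one F5.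
- Silylation (TBSCl, imidazole) gives the axial ether (1R,2R,5S)-2-(tert-butyldimethylsilyloxy)-8-oxabicyclo[3.2.1]octan-3-one F6, and equilibration with DBU should move the substituent into the more stable equatorial position, which is 9.

2. Step 9.
- What may go wrong: chelate control may erode because magnesium can also bind the ester carbonyl together with the ring oxygen. The α-alkoxy aldehyde may epimerise before it reacts.
- Fallback (sets out from 13, returns at 14): C11 is set by a catalyst acting on a ketone instead of by substrate chelation.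
- Aldehyde 13 is methylated without regard to facial control (MeMgBr, THF, −78 °C) to methyl (2S)-2-(tert-butyldimethylsilyloxy)-2-[(2R,5S)-5-(1-hydroxyethyl)oxolan-2-yl]acetate as its C11 epimers F7.
- Buffered Dess–Martin oxidation gives methyl (2S)-2-(tert-butyldimethylsilyloxy)-2-[(2R,5S)-5-acetyloxolan-2-yl]acetate F8.
- Corey–Bakshi–Shibata reduction with (R)-Me-CBS and BH3·SMe2 treats the oxolanyl group as the large and methyl as the small substituent, and should give the (11S) carbinol 14.

3. Step 18.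
- What may go wrong: the activated acyl species may isomerise from Z to E, because the 4-methoxyphenyl donor lowers the rotation barrier and DMAP can add reversibly.
- Fallback (sets out from 20, returns at 24): the Z alkene is made after the ester bond.
- Alcohol 20 is esterified (DCC, DMAP, CH2Cl2, 0 °C) with commercial 3-(4-methoxyphenyl)prop-2-ynoic acid to give the C11 3-(4-methoxyphenyl)prop-2-ynoate F9.
- Lindlar semi-hydrogenation (Pd/CaCO3–Pb, quinoline, H2, EtOAc) adds hydrogen syn to the alkyne to give 24. The conjugated lactone alkene should react much more slowly.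

Further compounds
F1 | step 3 | 2,4-dibromo-8-oxabicyclo[3.2.1]oct-6-en-3-one (C–Br epimers) | BrC1[C@@H]2C=C[C@H](C(Br)C1=O)O2
F2 | step 3 | meso-8-oxabicyclo[3.2.1]oct-6-en-3-one | C1[C@@H]2C=C[C@H](CC1=O)O2
F3 | step 3 | meso-8-oxabicyclo[3.2.1]octan-3-one | C1[C@@H]2CC[C@H](CC1=O)O2
F4 | step 3 | (1R,5S)-3-(trimethylsilyloxy)-8-oxabicyclo[3.2.1]oct-2-ene | C1[C@@H]2CC[C@H](C=C1O[Si](C)(C)C)O2
F5 | step 3 | (1R,2R,5S)-2-hydroxy-8-oxabicyclo[3.2.1]octan-3-one (axial OH) | C1[C@@H]2CC[C@H]([C@@H](O)C1=O)O2
F6 | step 3 | (1R,2R,5S)-2-(tert-butyldimethylsilyloxy)-8-oxabicyclo[3.2.1]octan-3-one (axial OTBS) | C1[C@@H]2CC[C@H]([C@@H](O[Si](C)(C)C(C)(C)C)C1=O)O2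
F7 | step 9 | methyl (2S)-2-(tert-butyldimethylsilyloxy)-2-[(2R,5S)-5-(1-hydroxyethyl)oxolan-2-yl]acetate (C11 epimers) | CC(O)[C@@H]1CC[C@H]([C@H](O[Si](C)(C)C(C)(C)C)C(=O)OC)O1
F8 | step 9 | methyl (2S)-2-(tert-butyldimethylsilyloxy)-2-[(2R,5S)-5-acetyloxolan-2-yl]acetate | CC(=O)[C@@H]1CC[C@H]([C@H](O[Si](C)(C)C(C)(C)C)C(=O)OC)O1
F9 | step 18 | C11 3-(4-methoxyphenyl)prop-2-ynoate of alcohol 20 | COc1ccc(C#CC(=O)O[C@@H](C)[C@@H]2CC[C@H]([C@H](O[Si](C)(C)C(C)(C)C)[C@H]3CC=CC(=O)O3)O2)cc1
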